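## Retrosynthetic overview
- The C11–OH and the C6=C7 alkene come last, from a singlet-oxygen ene reaction on a 7(11)-en-8-one. The C4 acetate and C3 angelate come from a 3α,4α-cis-diol, and that diol from α-face osmylation of a C3=C4 alkene (eudesma-3,7(11)-dien-8-one).
- This bicyclic dienone is cut at C4–C5 and C9–C10 to an acyclic, achiral 1,5-enyne that carries a 2-silyloxydiene terminus. One gold(I)-catalysed cation–olefin bicyclisation closes the ester-bearing ring (C1–C5, C10) first and the enone ring (C5–C10) last.
- Enabling feature: the trans fusion H–C5/CH3–C10 is the anti-addition pattern of an (E)-C5=C10 alkene. It lies between C3–C4(CH3), where the cis-diol stands for an alkene and that alkene for a methyl alkyne two CH2 away from C10, and C9H2–C8(=O), a ketone whose α-CH2 sits on quaternary C10 and therefore stands for an enol ether.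
- The enyne is built from geranyl acetate (C1–C6, C10, C14), one carbon each from the Ohira–Bestmann reagent (C4) and MeI (C15), and pent-3-yn-2-one plus a cuprate methyl (C7–C9, C11–C13).

Key step: step 8

Remark on numbering: eudesmane numbering is used in the text. C1–C5/C10 is the ring with the two esters, C5–C10 the enone ring, C14 the CH3 on C10, C15 the CH3 on C4, and C11–C13 the hydroxyisopropyl group.
Remark: the sense of induction of the ligand in step 8 is not known for this substrate class. Whichever antipode gives (5R,10R) is used.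

## Route

Step 1
Reactants: 1 geranyl acetate
Product: 2 6,7-epoxygeranyl acetate (racemic at the epoxide)
Conditions: mCPBA, CH2Cl2, 0 °C
Reagents that add atoms: mCPBA, OOC(=O)c1cccc(Cl)c1
Why: Prilezhaev epoxidation picks the electron-richer remote trisubstituted alkene because the 2,3-alkene is deactivated by the allylic acetate, and the new stereocentre is destroyed in step 2, so the racemate serves.

Step 2
Reactants: 2 6,7-epoxygeranyl acetate
Product: 4 (2E)-3-methyl-6-oxohex-2-en-1-yl acetate, via 6,7-diol 3 (not isolated)
Conditions: H5IO6, THF/Et2O, 0 °C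
Reagents that add atoms: none
Why: Acidic opening of the epoxide to the glycol and Malaprade cleavage in one flask remove the isopropylidene end and leave the (E)-alkene and the acetate untouched.

Step 3
Reactants: 4 (2E)-3-methyl-6-oxohex-2-en-1-yl acetate
Product: 6 (2E)-3-methylhept-2-en-6-yn-1-ol, via alkynyl acetate 5 (not isolated)
Conditions: dimethyl (1-diazo-2-oxopropyl)phosphonate, K2CO3, MeOH, 0 °C → rt
Reagents that add atoms: dimethyl (1-diazo-2-oxopropyl)phosphonate, CC(=O)C(=[N+]=[N-])P(=O)(OC)OC
Why: Seyferth–Gilbert homologation with the Ohira–Bestmann reagent converts the enolisable aldehyde into the terminal alkyne under mild base, and the same K2CO3/MeOH medium transesterifies the acetate.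

Step 4
Reactants: 6 (2E)-3-methylhept-2-en-6-yn-1-ol
Product: 8 (2E)-3-methyloct-2-en-6-yn-1-ol, via dilithio alkoxide-acetylide 7 (not isolated)
Conditions: n-BuLi (2.1 equiv), THF, −78 → 0 °C; MeI (1.1 equiv), DMPU, 0 °C → rt; H2O
Reagents that add atoms: iodomethane, CI
Why: This is an acetylide alkylation in which the carbanion of the dianion is far more nucleophilic toward MeI than the lithium alkoxide in THF, so only carbon should be methylated.

Step 5
Reactants: 8 (2E)-3-methyloct-2-en-6-yn-1-ol
Product: 9 (2E)-1-bromo-3-methyloct-2-en-6-yne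
Conditions: CBr4, PPh3, CH2Cl2, 0 °C
Reagents that add atoms: tetrabromomethane, BrC(Br)(Br)Br
Why: The Appel reaction replaces the primary allylic OH by SN2 under neutral conditions, without allylic shift or loss of the (E)-geometry.

Step 6
Reactants: 9 (2E)-1-bromo-3-methyloct-2-en-6-yne; 10 pent-3-yn-2-one
Product: 12 4-methyl-3-[(2E)-3-methyloct-2-en-6-yn-1-yl]pent-3-en-2-one, via lithium allenolate 11 (not isolated)
Conditions: Me2CuLi (from MeLi, CuI), Et2O/THF, −78 °C, 10; then 9, DMPU, −78 → 0 °C
Reagents that add atoms: lithium dimethylcuprate, [Li+].C[Cu-]C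
Why: In this tandem conjugate addition–alkylation the Gilman cuprate adds to the ynone and the allenolate is allylated at its α-carbon by the primary allylic bromide, and since both β-substituents are methyl no alkene geometry has to be controlled.

Step 7
Reactants: 12 4-methyl-3-[(2E)-3-methyloct-2-en-6-yn-1-yl]pent-3-en-2-one
Product: 14 2-(tert-butyldimethylsilyloxy)-4-methyl-3-[(2E)-3-methyloct-2-en-6-yn-1-yl]penta-1,3-diene, via lithium dienolate 13 (not isolated)
Conditions: LDA, THF, −78 °C; TBSCl, DMPU, −78 °C → rt
Reagents that add atoms: tert-butyldimethylsilyl chloride, CC(C)(C)[Si](C)(C)Cl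
Why: Kinetic α′-deprotonation of the acetyl CH3 and O-silylation give the cross-conjugated 2-silyloxydiene, as is known for mesityl oxide type enones, and no other proton in the molecule is of comparable kinetic acidity.

Step 8
Reactants: 14 2-(tert-butyldimethylsilyloxy)-4-methyl-3-[(2E)-3-methyloct-2-en-6-yn-1-yl]penta-1,3-diene
Product: 15 (5R,10R)-eudesma-3,7(11)-dien-8-one (trans-fused 5,8a-dimethyl-3-(propan-2-ylidene)-3,4,4a,7,8,8a-hexahydronaphthalen-2(1H)-one; 5α-H and 10β-CH3)
Conditions: [DTBM-MeO-BIPHEP](AuCl)2 (3 mol %, ligand antipode chosen for the 5R,10R configuration), AgSbF6 (6 mol %), i-PrOH (1.1 equiv), m-xylene/CH2Cl2, −20 °C → rt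
Reagents that add atoms: none
Why: Proposed new method: the cationic gold(I) centre binds the only alkyne (C3≡C4), the (E)-C5=C10 alkene attacks C4 anti to gold (cyclopropyl gold carbene/tertiary C10 cation), the CH2 terminus C9 of the 2-silyloxydiene captures C10 from the opposite face, the silyl oxocarbenium ion passes its silyl group to 2-propanol, and the proton set free cleaves the C3–Au bond and returns the catalyst. The closest known reaction types are the gold(I)-catalysed 6-endo polycyclisation of 1,5-enynes ended by phenols, acids or arenes, the enantioselective alkyne-initiated polyene cyclisation with digold complexes of atropisomeric bisphosphines, and the carbocyclisation of silyl enol ethers onto gold-activated alkynes; new are the carbon termination by a silyl dienol ether inside such a cascade and the asymmetric induction in the 1,5-enyne series. The ring C1–C5/C10 closes first in a 6-endo-dig mode (6-endo-trig at the alkene) through bond C4–C5, and the ring C5–C10 closes last in a 6-endo-trig mode at the enol ether through bond C9–C10. The relative configuration of C5 and C10 follows from stereospecific anti addition of C4 and C9 across the (E)-alkene in a chair–chair array, which can only give the trans fusion, and the absolute configuration follows from the alkene face that the chiral bisphosphine pocket presents to the bound alkyne. The step needs chemoselective activation (secured by the alkynophilic catalyst and a single alkyne), endo regiochemistry (secured by the two-carbon tether C1–C2, which excludes an exo-dig closure, and by the methyl group on C10, which localises the charge there) and C- instead of O-termination (secured by the O-silyl group, while the tetrasubstituted C7=C11 alkene cannot reach C10 and the hindered alcohol is a poor competitor for the cation).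

Step 9
Reactants: 15 (5R,10R)-eudesma-3,7(11)-dien-8-one
Product: 16 (3R,4S,5R,10R)-3α,4α-dihydroxyeudesm-7(11)-en-8-one
Conditions: OsO4 (2 mol %), NMO, acetone/H2O, rt
Reagents that add atoms: osmium tetroxide (catalytic oxygen carrier), O=[Os](=O)(=O)=O; N-methylmorpholine N-oxide, C[N+]1([O-])CCOCC1; water, O
Why: In the Upjohn dihydroxylation OsO4 prefers the electron-rich trisubstituted C3=C4 alkene over the hindered, electron-poor tetrasubstituted enone alkene and adds syn from the α face, opposite to the axial C10 methyl group, which sets C3 and C4 in one event.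

Step 10
Reactants: 16 (3R,4S,5R,10R)-3α,4α-dihydroxyeudesm-7(11)-en-8-one; 17 angelic acid
Product: 19 3α-angeloyloxy-4α-hydroxyeudesm-7(11)-en-8-one, via mixed anhydride 18 (not isolated)
Conditions: 17, 2,4,6-trichlorobenzoyl chloride, Et3N, toluene, rt; then 16, 80 °C
Reagents that add atoms: none
Why: Yamaguchi-type esterification through the mixed anhydride without DMAP keeps the (Z)-geometry of the angelate, and only the secondary C3–OH should react because the tertiary C4–OH is much more hindered.

Step 11
Reactants: 19 3α-angeloyloxy-4α-hydroxyeudesm-7(11)-en-8-one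
Product: 20 4α-acetoxy-3α-angeloyloxyeudesm-7(11)-en-8-one
Conditions: Ac2O, TMSOTf (5 mol %), CH2Cl2, −20 °C
Reagents that add atoms: acetic anhydride, CC(=O)OC(C)=O
Why: Silyl triflate-catalysed acylation with the anhydride is fast for tertiary alcohols at low temperature, so acetylation should outrun ionisation at C4 and angeloyl migration, and no other free hydroxyl group is present at this stage.

Step 12
Reactants: 20 4α-acetoxy-3α-angeloyloxyeudesm-7(11)-en-8-one
Product: 22 (3R,4S,5R,10R)-4α-acetoxy-3α-angeloyloxy-11-hydroxyeudesm-6-en-8-one (target), via 11-hydroperoxide 21 (not isolated)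
Conditions: O2, tetraphenylporphyrin (cat.), visible light, CH2Cl2, 0 °C; then PPh3
Reagents that add atoms: dioxygen, O=O
Why: In the Schenck ene reaction singlet oxygen attacks the s-cis tetrasubstituted enone (pulegone type) with the known geminal selectivity, binding to C11 and taking a hydrogen from the C6H2 group geminal to the carbonyl, which moves the alkene to C6=C7; PPh3 then reduces the hydroperoxide, the electron-poor angelate alkene is far less reactive, and no stereocentre is touched.

## Compound list
1 | geranyl acetate | CC(C)=CCC/C(C)=C/COC(C)=O | starting material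
2 | 6,7-epoxygeranyl acetate (racemic) | CC1(C)OC1CC/C(C)=C/COC(C)=O | intermediate
3 | (2E)-6,7-dihydroxy-3,7-dimethyloct-2-en-1-yl acetate (not isolated) | CC(C)(O)C(O)CC/C(C)=C/COC(C)=O | intermediate
4 | (2E)-3-methyl-6-oxohex-2-en-1-yl acetate | O=CCC/C(C)=C/COC(C)=O | intermediate
5 | (2E)-3-methylhept-2-en-6-yn-1-yl acetate (not isolated) | C#CCC/C(C)=C/COC(C)=O | intermediate
6 | (2E)-3-methylhept-2-en-6-yn-1-ol | C#CCC/C(C)=C/CO | intermediate
7 | dilithio alkoxide-acetylide of 6 (not isolated) | [Li+].[Li+].[C-]#CCC/C(C)=C/C[O-] | intermediate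
8 | (2E)-3-methyloct-2-en-6-yn-1-ol | CC#CCC/C(C)=C/CO | intermediate
9 | (2E)-1-bromo-3-methyloct-2-en-6-yne | CC#CCC/C(C)=C/CBr | intermediate
10 | pent-3-yn-2-one | CC#CC(C)=O | starting material
11 | lithium 4-methylpenta-2,3-dien-2-olate (not isolated) | CC([O-])=C=C(C)C.[Li+] | intermediate
12 | 4-methyl-3-[(2E)-3-methyloct-2-en-6-yn-1-yl]pent-3-en-2-one | CC#CCC/C(C)=C/CC(=C(C)C)C(C)=O | intermediate
13 | lithium cross-conjugated dienolate of 12 (not isolated) | CC#CCC/C(C)=C/CC(=C(C)C)C(=C)[O-].[Li+] | intermediate
14 | 2-(tert-butyldimethylsilyloxy)-4-methyl-3-[(2E)-3-methyloct-2-en-6-yn-1-yl]penta-1,3-diene | CC#CCC/C(C)=C/CC(=C(C)C)C(=C)O[Si](C)(C)C(C)(C)C | intermediate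
15 | (5R,10R)-eudesma-3,7(11)-dien-8-one | CC1=CCC[C@]2(C)CC(=O)C(=C(C)C)C[C@@H]12 | intermediate
16 | (3R,4S,5R,10R)-3α,4α-dihydroxyeudesm-7(11)-en-8-one | O[C@@H]1CC[C@]2(C)CC(=O)C(=C(C)C)C[C@H]2[C@]1(C)O | intermediate
17 | angelic acid, (Z)-2-methylbut-2-enoic acid | C/C=C(/C)C(=O)O | starting material
18 | angelic 2,4,6-trichlorobenzoic anhydride (not isolated) | C/C=C(/C)C(=O)OC(=O)c1c(Cl)cc(Cl)cc1Cl | intermediate
19 | 3α-angeloyloxy-4α-hydroxyeudesm-7(11)-en-8-one | C/C=C(/C)C(=O)O[C@@H]1CC[C@]2(C)CC(=O)C(=C(C)C)C[C@H]2[C@]1(C)O | intermediate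
20 | 4α-acetoxy-3α-angeloyloxyeudesm-7(11)-en-8-one | C/C=C(/C)C(=O)O[C@@H]1CC[C@]2(C)CC(=O)C(=C(C)C)C[C@H]2[C@]1(C)OC(C)=O | intermediate
21 | 4α-acetoxy-3α-angeloyloxy-11-hydroperoxyeudesm-6-en-8-one (not isolated) | C/C=C(/C)C(=O)O[C@@H]1CC[C@]2(C)CC(=O)C(C(C)(C)OO)=C[C@H]2[C@]1(C)OC(C)=O | intermediate
22 | (3R,4S,5R,10R)-4α-acetoxy-3α-angeloyloxy-11-hydroxyeudesm-6-en-8-one | C/C=C(/C)C(=O)O[C@@H]1CC[C@]2(C)CC(=O)C(C(C)(C)O)=C[C@H]2[C@]1(C)OC(C)=O | target

Total step count: 12. Longest linear sequence: 12 steps (1 → 22).

## Steps most likely to fail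

**Step 8.** The chiral gold complex may discriminate poorly between the two alkene faces, because the stereogenic ligand is far from the reacting alkene in a linear gold(I) complex. The fallback replaces catalyst control by a classical resolution built on known reactions. It sets out from 14.
- The bicyclisation is run with the achiral catalyst [JohnPhosAu(NCMe)]SbF6 and i-PrOH. This should give 15 together with its mirror image ent-eudesma-3,7(11)-dien-8-one F1.
- Upjohn dihydroxylation of the mixture gives 16 together with the ent-diol F2.
- Steglich esterification of the secondary C3–OH with (S)-O-methylmandelic acid gives the mandelate of 16 F3 and the diastereomeric mandelate of the ent-diol F4. These are separated by chromatography or crystallisation.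
- Methanolysis of the mandelate of 16 with K2CO3 in MeOH comes back to the route at 16.

**Step 6.** C-allylation of the allenolate may be sluggish, and methyl transfer from residual copper species to the allylic bromide may compete. The fallback builds the tetrasubstituted enone stepwise. It sets out from 9.
- C-alkylation of pentane-2,4-dione (K2CO3, acetone) gives the 3-alkylated pentane-2,4-dione F5.
- NaH and PhNTf2 convert it into the β-triflyloxy enone F6. Either alkene isomer serves, because the carbon concerned ends as a gem-dimethyl carbon.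
- Addition–elimination with Me2CuLi at −78 °C comes back to the route at 12.

**Step 11.** Acylation of the hindered tertiary C4–OH may be slow. That would leave time for migration of the angeloyl group to C4–O, followed by fast acetylation of the freed C3–OH, or for elimination at C4. The fallback changes the order of ester introduction. It sets out from 16.
- TESCl and imidazole silylate only the secondary alcohol and give the 3-O-TES ether F7.
- The tertiary alcohol, now without an acyl neighbour, is acetylated under forcing conditions (Ac2O, DMAP, Et3N, 50 °C) to the 3-O-TES 4-acetate F8.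
- HF·pyridine in THF at 0 °C removes the silyl group in an acidic medium that suppresses acetyl migration and gives the 3-hydroxy 4-acetate F9.
- This is esterified at once with mixed anhydride 18 in toluene, which comes back to the route at 20.

## Further compounds
F1 | step 8 | (5S,10S)-eudesma-3,7(11)-dien-8-one (ent-15) | CC1=CCC[C@@]2(C)CC(=O)C(=C(C)C)C[C@H]12
F2 | step 8 | (3S,4R,5S,10S)-3,4-dihydroxyeudesm-7(11)-en-8-one (ent-16) | O[C@H]1CC[C@@]2(C)CC(=O)C(=C(C)C)C[C@@H]2[C@@]1(C)O
F3 | step 8 | 3-O-[(S)-methoxy(phenyl)acetyl] ester of 16 | CO[C@H](C(=O)O[C@@H]1CC[C@]2(C)CC(=O)C(=C(C)C)C[C@H]2[C@]1(C)O)c1ccccc1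
F4 | step 8 | 3-O-[(S)-methoxy(phenyl)acetyl] ester of ent-16 | CO[C@H](C(=O)O[C@H]1CC[C@@]2(C)CC(=O)C(=C(C)C)C[C@@H]2[C@@]1(C)O)c1ccccc1
F5 | step 6 | 3-[(2E)-3-methyloct-2-en-6-yn-1-yl]pentane-2,4-dione | CC#CCC/C(C)=C/CC(C(C)=O)C(C)=O
F6 | step 6 | 3-acetyl-6-methylundeca-2,5-dien-9-yn-2-yl triflate (5E; 2E/2Z mixture) | CC#CCC/C(C)=C/CC(C(C)=O)=C(C)OS(=O)(=O)C(F)(F)F
F7 | step 11 | 4α-hydroxy-3α-(triethylsilyloxy)eudesm-7(11)-en-8-one | CC[Si](CC)(CC)O[C@@H]1CC[C@]2(C)CC(=O)C(=C(C)C)C[C@H]2[C@]1(C)O
F8 | step 11 | 4α-acetoxy-3α-(triethylsilyloxy)eudesm-7(11)-en-8-one | CC[Si](CC)(CC)O[C@@H]1CC[C@]2(C)CC(=O)C(=C(C)C)C[C@H]2[C@]1(C)OC(C)=O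
F9 | step 11 | 4α-acetoxy-3α-hydroxyeudesm-7(11)-en-8-one | O[C@@H]1CC[C@]2(C)CC(=O)C(=C(C)C)C[C@H]2[C@]1(C)OC(C)=O
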